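The synthesis builds the phthalide benzene ring last, from open-chain partners, instead of substituting a preformed arene. The feature exploited is the ring pattern itself. Oxygen sits on C5 and C7, the lactone carbonyl C1 on C7a and the carbinol C3 on C3a. This matches a 1,3-dioxygenated diene (C4–C7) joined to a 4-oxygenated alk-2-ynoate (C3a, C7a, C1, C3). One thermal cycloaddition–aromatisation, finished with fluoride in the same flask, forms C4–C3a, C7–C7a and O2–C1, closing both the benzene and the lactone ring. The precursor is a methyl (R)-4-silyloxydec-2-ynoate already carrying the finished (2S,5R,7S)-spiroketal, hence all four stereocentres.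

Key step: step 9

Stereochemical reading of the target: 3R in the phthalide and 2''S, 5''R, 7''S in the spiroketal (double-primed locants). Each alkyl group lies trans to the oxygen of the other ring.

Design remark: a 1,6-dioxaspiro[4.4]nonane has little thermodynamic bias at C5'' and epimerises with trace acid. The single spiro epimer is therefore secured early with acid recycling, and every later step is run buffered or basic.

Assumption: (S,S)-ProPhenol is taken to deliver the alkynylzinc to the Si face of an unbranched aliphatic aldehyde, giving the 4R alcohol. Both antipodes are commercial, so the sense is checked by Mosher ester analysis on a trial run and the ligand is exchanged if needed.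

Step 1
Reactants: 1 methyl acetoacetate
Product: 2 methyl (E)-3-methoxybut-2-enoate
Conditions: HC(OMe)3, H2SO4 (cat.), MeOH, rt; distillation
Reagents that add atoms: trimethyl orthoformate, COC(OC)OC
Why: Acid-catalysed enol etherification of a β-keto ester (ketalisation by the orthoester, then loss of methanol) should give the conjugated E-enol ether as the thermodynamic product, and no stereocentre is formed.

Step 2
Reactants: 2 methyl (E)-3-methoxybut-2-enoate
Product: 3 (E)-1,3-dimethoxy-1-(trimethylsilyloxy)buta-1,3-diene (Brassard's diene)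
Conditions: LiN(iPr)2 (commercial solution), THF, −78 °C; Me3SiCl, −78 °C → rt; distillation
Reagents that add atoms: chlorotrimethylsilane, C[Si](C)(C)Cl
Why: Kinetic γ-deprotonation gives the extended dienolate, whose oxygen is trapped by the silyl chloride (silyl ketene acetal formation), and the C1=C2 geometry is of no consequence because C1 becomes an aromatic carbon.

Step 3
Reactants: 4 racemic 1,2-epoxydec-9-ene
Product: 5 (S)-1,2-epoxydec-9-ene
Conditions: (S,S)-(salen)Co(OAc) [salen = dianion of N,N'-bis(3,5-di-tert-butylsalicylidene)cyclohexane-1,2-diamine] (0.5 mol %), H2O (0.55 equiv), neat, 0 °C → rt; distillation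
Reagents that add atoms: none
Why: In the Jacobsen hydrolytic kinetic resolution the (S,S)-cobalt salen acetate (trivalent cobalt) hydrolyses the (R)-epoxide much faster, so the unreacted (S)-epoxide, whose carbinol carbon becomes C2'', is distilled away from the diol.

Step 4
Reactants: 6 acetone N,N-dimethylhydrazone; 7 (S)-propylene oxide
Product: 8 (S)-5-(2,2-dimethylhydrazinylidene)hexan-2-ol
Conditions: nBuLi, THF, −78 → 0 °C; 7, 0 °C → rt; H2O
Reagents that add atoms: none
Why: In this Corey–Enders azaenolate alkylation the lithiated hydrazone opens the epoxide by SN2 at its CH2 terminus, so the C–O stereocentre (future C7'', S) is carried over untouched.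

Step 5
Reactants: 8 (S)-5-(2,2-dimethylhydrazinylidene)hexan-2-ol; 5 (S)-1,2-epoxydec-9-ene
Product: 12 (2S,5R,7S)-7-methyl-2-(oct-7-en-1-yl)-1,6-dioxaspiro[4.4]nonane, via dihydroxy hydrazone 9 (not isolated), via keto diol 10 (not isolated), via (5S)-spiroketal epimer 11 (not isolated)
Conditions: nBuLi (2.1 equiv), THF, −78 → 0 °C; 5, 0 °C → rt; 1 M aq HCl, THF, rt; chromatography on Et3N-washed SiO2; fractions rich in 11: camphorsulfonic acid (cat.), CH2Cl2, rt, then re-chromatographed
Reagents that add atoms: none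
Why: A second azaenolate alkylation, regioselective for the less substituted methyl side of the dimethylhydrazone, opens 5 at its terminus without touching C2''; acid hydrolysis then frees keto diol 10, which spiroketalises at once, and because C5'' equilibrates through the oxocarbenium ion with little bias it is set by separating 12 from 11 and recycling 11 under acid.

Step 6
Reactants: 12 (2S,5R,7S)-7-methyl-2-(oct-7-en-1-yl)-1,6-dioxaspiro[4.4]nonane
Product: 13 7-[(2S,5R,7S)-7-methyl-1,6-dioxaspiro[4.4]nonan-2-yl]heptanal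
Conditions: O3, CH2Cl2, NaHCO3 (solid), −78 °C (Sudan Red 7B end point); PPh3, −78 °C → rt
Reagents that add atoms: ozone, [O-][O+]=O
Why: Criegee ozonolysis with reductive work-up cleaves the only alkene, the ketal carbon offers no C–H bond to ozone, and the bicarbonate keeps out the acid that would epimerise C5''.

Step 7
Reactants: 13 7-[(2S,5R,7S)-7-methyl-1,6-dioxaspiro[4.4]nonan-2-yl]heptanal; 14 methyl propiolate
Product: 15 methyl (R)-4-hydroxy-10-[(2S,5R,7S)-7-methyl-1,6-dioxaspiro[4.4]nonan-2-yl]dec-2-ynoate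
Conditions: 14 (2.8 equiv), Me2Zn (2.95 equiv), (S,S)-ProPhenol (20 mol %), Ph3P=O (40 mol %), toluene, 4 °C; pH 7 phosphate buffer
Reagents that add atoms: none
Why: In the zinc–ProPhenol catalytic asymmetric alkynylation the dinuclear zinc pocket binds the aldehyde and the alkynylzinc formed from Me2Zn and 14, and delivers the alkynyl group to the Si face, which sets C4 (future C3) as R under pure catalyst control because the spiroketal centres are too remote to interfere.

Step 8
Reactants: 15 methyl (R)-4-hydroxy-10-[(2S,5R,7S)-7-methyl-1,6-dioxaspiro[4.4]nonan-2-yl]dec-2-ynoate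
Product: 16 methyl (R)-4-(tert-butyldimethylsilyloxy)-10-[(2S,5R,7S)-7-methyl-1,6-dioxaspiro[4.4]nonan-2-yl]dec-2-ynoate
Conditions: TBSCl, imidazole, DMF, 0 °C → rt
Reagents that add atoms: tert-butyldimethylsilyl chloride, CC(C)(C)[Si](C)(C)Cl
Why: Standard imidazole-promoted O-silylation is chosen because imidazole is too weak a base to isomerise the 4-hydroxy-ynoate, no Lewis acid touches the ketal, and the C4–O bond is not broken.

Step 9
Reactants: 16 methyl (R)-4-(tert-butyldimethylsilyloxy)-10-[(2S,5R,7S)-7-methyl-1,6-dioxaspiro[4.4]nonan-2-yl]dec-2-ynoate; 3 Brassard's diene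
Product: 20 (3R)-7-hydroxy-5-methoxy-3-{6-[(2S,5R,7S)-7-methyl-1,6-dioxaspiro[4.4]nonan-2-yl]hexyl}isobenzofuran-1(3H)-one, via cyclohexadiene cycloadduct 17 (not isolated), via aryl silyl ether 18 (not isolated), via hydroxy ester 19 (not isolated)
Conditions: 3 (4 equiv, in two portions), neat, sealed tube, 120 °C; cool, THF, Bu4NF (4 equiv), 0 °C → rt; pH 7 phosphate buffer
Reagents that add atoms: none
Why: The electron-rich ketene silyl acetal diene 3 and the electron-poor ynoate 16 should combine in a strongly asynchronous [4+2] cycloaddition (at the limit a Michael–Claisen sequence), in which the unsubstituted CH2 terminus of 3 attacks the ynoate β-carbon (C4–C3a) and the ketene-acetal carbon bonds to the α-carbon (C7–C7a) to give cyclohexadiene 17. Compound 17 aromatises by 1,4-loss of methanol to aryl silyl ether 18, fluoride strips both silyl groups to 19, and the C3 alkoxide attacks the neighbouring methyl ester to give 20, while any material that loses silanol instead already carries the C7 methyl ether and ends as 21, so both channels converge. The closest known reaction type is the Diels–Alder/aromatisation of 1-alkoxy-1-silyloxy-1,3-dienes with alkynoates to resorcylates, applied here to a β-branched ynoate. The benzene ring closes by intermolecular [4+2] union of a four-carbon and a two-carbon unit, and the lactone closes by 5-exo-trig acyl substitution. No lasting stereocentre is created (the ketal carbon of 17 vanishes on aromatisation), and C3 stays R because its C–O and C–H bonds are never touched. Only regioselectivity is required and the matched polarisation of the two partners secures it, while the acid-free medium (excess ketene acetal scavenges protic acid, fluoride is basic) protects the labile C5'' centre.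

Step 10
Reactants: 20 (3R)-7-hydroxy-5-methoxy-3-{6-[(2S,5R,7S)-7-methyl-1,6-dioxaspiro[4.4]nonan-2-yl]hexyl}isobenzofuran-1(3H)-one
Product: 21 (3R)-5,7-dimethoxy-3-{6-[(2S,5R,7S)-7-methyl-1,6-dioxaspiro[4.4]nonan-2-yl]hexyl}isobenzofuran-1(3H)-one
Conditions: MeI, K2CO3, acetone, 45 °C; chromatography on Et3N-washed SiO2
Reagents that add atoms: iodomethane, CI
Why: Williamson O-methylation of the hydrogen-bonded C7 phenol should proceed cleanly because carbonate is too weak to deprotonate C3–H and basic conditions leave the spiroketal untouched.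

Compound list
1 | methyl acetoacetate | CC(=O)CC(=O)OC | starting material
2 | methyl (E)-3-methoxybut-2-enoate | CO/C(C)=C/C(=O)OC | intermediate
3 | (E)-1,3-dimethoxy-1-(trimethylsilyloxy)buta-1,3-diene (Brassard's diene) | C=C(OC)/C=C(\OC)O[Si](C)(C)C | intermediate
4 | racemic 1,2-epoxydec-9-ene | C=CCCCCCCC1CO1 | starting material
5 | (S)-1,2-epoxydec-9-ene | C=CCCCCCC[C@H]1CO1 | intermediate
6 | acetone N,N-dimethylhydrazone | CC(C)=NN(C)C | starting material
7 | (S)-propylene oxide | C[C@H]1CO1 | starting material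
8 | (S)-5-(2,2-dimethylhydrazinylidene)hexan-2-ol | C[C@H](O)CCC(C)=NN(C)C | intermediate
9 | (2S,8S)-5-(2,2-dimethylhydrazinylidene)hexadec-15-ene-2,8-diol | C[C@H](O)CCC(=NN(C)C)CC[C@@H](O)CCCCCCC=C | intermediate
10 | (2S,8S)-2,8-dihydroxyhexadec-15-en-5-one | C[C@H](O)CCC(=O)CC[C@@H](O)CCCCCCC=C | intermediate
11 | (2S,5S,7S)-7-methyl-2-(oct-7-en-1-yl)-1,6-dioxaspiro[4.4]nonane | C=CCCCCCC[C@H]1CC[C@]2(CC[C@H](C)O2)O1 | intermediate
12 | (2S,5R,7S)-7-methyl-2-(oct-7-en-1-yl)-1,6-dioxaspiro[4.4]nonane | C=CCCCCCC[C@H]1CC[C@@]2(CC[C@H](C)O2)O1 | intermediate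
13 | 7-[(2S,5R,7S)-7-methyl-1,6-dioxaspiro[4.4]nonan-2-yl]heptanal | O=CCCCCCC[C@H]1CC[C@@]2(CC[C@H](C)O2)O1 | intermediate
14 | methyl propiolate | C#CC(=O)OC | starting material
15 | methyl (R)-4-hydroxy-10-[(2S,5R,7S)-7-methyl-1,6-dioxaspiro[4.4]nonan-2-yl]dec-2-ynoate | COC(=O)C#C[C@@H](CCCCCC[C@H]1CC[C@@]2(CC[C@H](C)O2)O1)O | intermediate
16 | methyl (R)-4-(tert-butyldimethylsilyloxy)-10-[(2S,5R,7S)-7-methyl-1,6-dioxaspiro[4.4]nonan-2-yl]dec-2-ynoate | COC(=O)C#C[C@@H](CCCCCC[C@H]1CC[C@@]3(CC[C@H](C)O3)O1)O[Si](C)(C)C(C)(C)C | intermediate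
17 | methyl 2-{(1R)-1-(tert-butyldimethylsilyloxy)-7-[(2S,5R,7S)-7-methyl-1,6-dioxaspiro[4.4]nonan-2-yl]heptyl}-4,6-dimethoxy-6-(trimethylsilyloxy)cyclohexa-1,4-diene-1-carboxylate (C6 unassigned) | COC1=CC(OC)(O[Si](C)(C)C)C(C(=O)OC)=C(C1)[C@@H](CCCCCC[C@H]2CC[C@@]3(CC[C@H](C)O3)O2)O[Si](C)(C)C(C)(C)C | intermediate
18 | methyl 2-{(1R)-1-(tert-butyldimethylsilyloxy)-7-[(2S,5R,7S)-7-methyl-1,6-dioxaspiro[4.4]nonan-2-yl]heptyl}-4-methoxy-6-(trimethylsilyloxy)benzoate | COC(=O)c1c(O[Si](C)(C)C)cc(OC)cc1[C@@H](CCCCCC[C@H]2CC[C@@]3(CC[C@H](C)O3)O2)O[Si](C)(C)C(C)(C)C | intermediate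
19 | methyl 2-hydroxy-6-{(1R)-1-hydroxy-7-[(2S,5R,7S)-7-methyl-1,6-dioxaspiro[4.4]nonan-2-yl]heptyl}-4-methoxybenzoate | COC(=O)c1c(O)cc(OC)cc1[C@@H](CCCCCC[C@H]2CC[C@@]3(CC[C@H](C)O3)O2)O | intermediate
20 | (3R)-7-hydroxy-5-methoxy-3-{6-[(2S,5R,7S)-7-methyl-1,6-dioxaspiro[4.4]nonan-2-yl]hexyl}isobenzofuran-1(3H)-one | COc1cc(O)c2c(c1)[C@@H](CCCCCC[C@H]1CC[C@@]3(CC[C@H](C)O3)O1)OC2=O | intermediate
21 | (3R)-5,7-dimethoxy-3-{6-[(2S,5R,7S)-7-methyl-1,6-dioxaspiro[4.4]nonan-2-yl]hexyl}isobenzofuran-1(3H)-one | COc1cc(OC)c2c(c1)[C@@H](CCCCCC[C@H]1CC[C@@]3(CC[C@H](C)O3)O1)OC2=O | target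

Total step count: 10.
Longest linear sequence: 7 steps (3, 5, 6, 7, 8, 9, 10 from 4; equally 4, 5, 6, 7, 8, 9, 10 from 6 and 7).

Steps most likely to fail

1. Step 9.
- Risk: the cycloaddition may be too slow at the β-branched alkyne carbon, so that thermal silyl migration and decay of the diene outrun C–C bond formation. Prolonged heating may also erode the spiro centre.
- Fallback (preformed arene, lactone carbonyl added last): it sets out from 13 and returns at 21. Commercial 3,5-(MeO)2C6H3MgBr adds to 13 to give the epimeric benzylic alcohol F1. Dess–Martin periodinane buffered with NaHCO3 gives the aryl ketone F2. Corey–Bakshi–Shibata reduction with (S)-Me-CBS and BH3·SMe2 gives the (R)-carbinol F3. N-Bromosuccinimide with NaHCO3 brominates the ring position ortho to the side chain and para to a methoxy group, giving the aryl bromide F4. Carbonylative lactonisation (Pd(OAc)2, dppf, CO, K2CO3, DMF) then closes the lactone and delivers 21 directly.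

2. Step 5.
- Risk: the two non-polar, UV-silent spiro epimers may not resolve on silica, or may re-equilibrate during the separation.
- Fallback (separation moved to a derivative with a chromophore): it sets out from the unseparated mixture of 11 and 12 and returns at 13. Ozonolysis with NaBH4 work-up gives the primary alcohol F5 as both spiro epimers. 3,5-Dinitrobenzoyl chloride and pyridine convert it into the UV-active ester F6, which is expected to crystallise. Fractional crystallisation or preparative HPLC gives the (5R)-ester F7, while the (5S)-ester F8 is re-equilibrated with catalytic camphorsulfonic acid and returned to the separation. K2CO3 in MeOH frees the (5R)-alcohol F9, and Parikh–Doering oxidation (SO3·pyridine, DMSO, Et3N) gives 13.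

3. Step 7.
- Risk: facial discrimination may be modest with an unbranched, enolisable aldehyde, and self-aldol condensation may compete with the slow alkynyl transfer.
- Fallback (stereocentre set by reduction instead of addition): it sets out from 13 and returns at 15. Methyl propiolate lithiated with LiN(iPr)2 in THF at −78 °C adds to 13 to give the epimeric propargylic alcohol F10. Dess–Martin periodinane buffered with NaHCO3 gives the 4-oxo-ynoate F11. Midland reduction with (R)-Alpine-Borane (from (+)-α-pinene; acetaldehyde, then ethanolamine work-up) reduces the alkynyl ketone to the (R)-alcohol 15.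

Further compounds
F1 | step 9 | 1-(3,5-dimethoxyphenyl)-7-[(2S,5R,7S)-7-methyl-1,6-dioxaspiro[4.4]nonan-2-yl]heptan-1-ol (both C1 epimers) | COc1cc(OC)cc(c1)C(O)CCCCCC[C@H]1CC[C@@]2(CC[C@H](C)O2)O1
F2 | step 9 | 1-(3,5-dimethoxyphenyl)-7-[(2S,5R,7S)-7-methyl-1,6-dioxaspiro[4.4]nonan-2-yl]heptan-1-one | COc1cc(OC)cc(c1)C(=O)CCCCCC[C@H]1CC[C@@]2(CC[C@H](C)O2)O1
F3 | step 9 | (1R)-1-(3,5-dimethoxyphenyl)-7-[(2S,5R,7S)-7-methyl-1,6-dioxaspiro[4.4]nonan-2-yl]heptan-1-ol | COc1cc(OC)cc(c1)[C@@H](CCCCCC[C@H]1CC[C@@]2(CC[C@H](C)O2)O1)O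
F4 | step 9 | (1R)-1-(2-bromo-3,5-dimethoxyphenyl)-7-[(2S,5R,7S)-7-methyl-1,6-dioxaspiro[4.4]nonan-2-yl]heptan-1-ol | COc1cc(OC)c(Br)c(c1)[C@@H](CCCCCC[C@H]1CC[C@@]2(CC[C@H](C)O2)O1)O
F5 | step 5 | 7-[(2S,7S)-7-methyl-1,6-dioxaspiro[4.4]nonan-2-yl]heptan-1-ol (both C5 epimers) | OCCCCCCC[C@H]1CCC2(CC[C@H](C)O2)O1
F6 | step 5 | 7-[(2S,7S)-7-methyl-1,6-dioxaspiro[4.4]nonan-2-yl]heptyl 3,5-dinitrobenzoate (both C5 epimers) | O=C(OCCCCCCC[C@H]1CCC2(CC[C@H](C)O2)O1)c1cc(cc(c1)[N+](=O)[O-])[N+](=O)[O-]
F7 | step 5 | 7-[(2S,5R,7S)-7-methyl-1,6-dioxaspiro[4.4]nonan-2-yl]heptyl 3,5-dinitrobenzoate | O=C(OCCCCCCC[C@H]1CC[C@@]2(CC[C@H](C)O2)O1)c1cc(cc(c1)[N+](=O)[O-])[N+](=O)[O-]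
F8 | step 5 | 7-[(2S,5S,7S)-7-methyl-1,6-dioxaspiro[4.4]nonan-2-yl]heptyl 3,5-dinitrobenzoate | O=C(OCCCCCCC[C@H]1CC[C@]2(CC[C@H](C)O2)O1)c1cc(cc(c1)[N+](=O)[O-])[N+](=O)[O-]
F9 | step 5 | 7-[(2S,5R,7S)-7-methyl-1,6-dioxaspiro[4.4]nonan-2-yl]heptan-1-ol | OCCCCCCC[C@H]1CC[C@@]2(CC[C@H](C)O2)O1
F10 | step 7 | methyl 4-hydroxy-10-[(2S,5R,7S)-7-methyl-1,6-dioxaspiro[4.4]nonan-2-yl]dec-2-ynoate (both C4 epimers) | COC(=O)C#CC(O)CCCCCC[C@H]1CC[C@@]2(CC[C@H](C)O2)O1
F11 | step 7 | methyl 10-[(2S,5R,7S)-7-methyl-1,6-dioxaspiro[4.4]nonan-2-yl]-4-oxodec-2-ynoate | COC(=O)C#CC(=O)CCCCCC[C@H]1CC[C@@]2(CC[C@H](C)O2)O1
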